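**Plan**

- Cuts: the ester C(acyl)–O bond at C6; then, after redrawing the C3=C4 olefin with its C5–H as a C3 ketone conjugated to a C4=C5 olefin (retron of a reductive 1,3-transposition), the C4–C5 bond (aldol condensation, ring A) and the C1–C10 bond (Michael addition).
- Enabling feature: in ring A the olefinic carbon C4 (bearing the C15 methyl) is bonded to the ring-fusion methine C5, which also belongs to ring B. With a helper carbonyl at C3, C4 becomes the α-carbon of an ethyl ketone lying 1,5 (through C10, C1, C2) to a ring-B ketone at C5, and this array cyclizes and dehydrates to a cyclohexenone.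
- Forward order: ring B is bought ((+)-dihydrocarvone, hydrogenated); C1–C10 by chiral-imine Michael addition to ethyl vinyl ketone; ring A by C4–C5 aldol condensation; C6 oxygen through the 3,5-dienyl acetate; esterification; the C3 helper is reduced and excised with olefin transposition.
- Stereochemistry: C7 is bought; C10 is set in the Michael addition under control of the (R)-1-phenylethylamine auxiliary; C6 (β, axial) by axial oxygen delivery to the dienyl acetate; the temporary C3 carbinol by axial hydride delivery, and from it C5 by suprafacial hydrogen transfer in a diazene retro-ene step.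

Key step: step 4

Remark: positions follow eudesmane numbering (ring A = C1, C2, C3, C4, C5, C10; ring B = C5 to C10; C14 = methyl on C10; C15 = methyl on C4; isopropyl on C7), β is the face of the C14 methyl; commercial (+)-dihydrocarvone is taken as the (5R) compound, a mixture of C2 epimers, which is immaterial because C2 is planarized in steps 2 and 3.

**Route**

Step 1
Reactants: 1 (+)-dihydrocarvone, (5R)-2-methyl-5-(prop-1-en-2-yl)cyclohexan-1-one
Product: 2 (5R)-2-methyl-5-(propan-2-yl)cyclohexan-1-one (carvomenthone, C2 epimer mixture)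
Conditions: H2 (1 atm), 10% Pd/C, EtOAc, rt
Reagents that add atoms: none
Why: Heterogeneous catalytic hydrogenation should saturate the unhindered 1,1-disubstituted isopropenyl olefin and leave the ketone alone; the C5 stereocentre is not involved and no new one is created.

Step 2
Reactants: 2 (5R)-2-methyl-5-(propan-2-yl)cyclohexan-1-one; 3 (R)-1-phenylethylamine
Product: 4 (R)-N-[(5R)-2-methyl-5-(propan-2-yl)cyclohexylidene]-1-phenylethan-1-amine
Conditions: cat. TsOH·H2O, toluene, reflux, Dean–Stark
Reagents that add atoms: none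
Why: Acid-catalysed ketimine formation with azeotropic removal of water installs the chiral auxiliary; no new stereocentre is fixed, and C2 becomes labile through imine–enamine tautomerism.

Step 3
Reactants: 4 (R)-N-[(5R)-2-methyl-5-(propan-2-yl)cyclohexylidene]-1-phenylethan-1-amine; 5 ethyl vinyl ketone (pent-1-en-3-one)
Product: 7 (2S,5R)-2-methyl-2-(3-oxopentyl)-5-(propan-2-yl)cyclohexan-1-one, via Michael adduct imine 6 (not isolated)
Conditions: THF, rt to 40 °C; then 10% aq. AcOH, rt
Reagents that add atoms: water, O
Why: Chiral-imine Michael addition: the more substituted secondary enamine tautomer should add to the enone through a compact aza-ene-like transition state on the face of C2 anti to the phenyl group of the (R)-auxiliary, which sets the quaternary centre (2S, the future C10, side chain trans to the isopropyl group) as known for the isopropenyl analogue of this imine, and aqueous acid then hydrolyses the imine.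

Step 4
Reactants: 7 (2S,5R)-2-methyl-2-(3-oxopentyl)-5-(propan-2-yl)cyclohexan-1-one
Product: 9 (7R,10S)-eudesm-4-en-3-one (11,12-dihydro-α-cyperone; 7β-isopropyl and 10β-methyl), via aldol ketol 8 (not isolated)
Conditions: NaOMe, MeOH, reflux
Reagents that add atoms: none
Why: Methoxide reversibly enolizes the diketone, the enolate at C4 (the CH2 of the ethyl ketone) adds to the ring-B carbonyl carbon C5 to give ketol 8, and E1cB loss of water across C4–C5 should give the conjugated enone irreversibly. The closest known reaction type is the aldol-condensation half of a Robinson annulation of a 2-alkyl-2-(3-oxoalkyl)cyclohexanone. Ring A closes in a 6-(enolendo)-exo-trig mode. No stereocentre is retained from this step, because C4 and C5 of 8 become sp2; C10 is quaternary and C7 is not α to a carbonyl, so neither can epimerize, and the C5 configuration is deferred to step 10, where the C3 oxygen introduced here relays it. The step needs site selectivity among the enolates of 7: closure from C2 would give a four-membered ring, and closure from C6 onto C3 gives a bridged ketol that cannot dehydrate to a conjugated enone and reverts, so only the C4-to-C5 closure is drained by dehydration. The resulting enone holds the C3 carbonyl as a removable helper and activates C6 through its dienol, which the rest of the route uses.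

Step 5
Reactants: 9 (7R,10S)-eudesm-4-en-3-one
Product: 10 (7S,10S)-eudesma-3,5-dien-3-yl acetate
Conditions: isopropenyl acetate (solvent), cat. TsOH·H2O, reflux, acetone distilled off
Reagents that add atoms: isopropenyl acetate, CC(=C)OC(C)=O
Why: Acid-catalysed enol acetylation under thermodynamic control should give the extended heteroannular 3,5-dienyl acetate, as with steroidal 4-en-3-ones; no stereocentre is created.

Step 6
Reactants: 10 (7S,10S)-eudesma-3,5-dien-3-yl acetate
Product: 11 (6R,7S,10S)-6-hydroxyeudesm-4-en-3-one (6β-hydroxy)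
Conditions: mCPBA, dioxane/aq. phosphate buffer (pH 7.5), 0 °C to rt
Reagents that add atoms: mCPBA, OOC(=O)c1cccc(Cl)c1
Why: Peracid γ-hydroxylation of a dienyl acetate: electrophilic oxygen should be delivered to C6, the terminus of the dienol system, with collapse to the enone and loss of the acetyl group, and axial β attack (chair-like ring B, no allylic 1,3-strain between the new C6 substituent and the C15 methyl) should give the 6β alcohol as in the steroid series.

Step 7
Reactants: 12 (E)-4-hydroxycinnamic acid (p-coumaric acid)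
Product: 14 (E)-3-[4-(tert-butyldimethylsilyloxy)phenyl]prop-2-enoic acid, via bis-silylated compound 13 (not isolated)
Conditions: TBSCl, imidazole, DMF, rt; then cat. K2CO3, THF/MeOH/H2O, rt
Reagents that add atoms: tert-butyldimethylsilyl chloride, CC(C)(C)[Si](C)(C)Cl
Why: Exhaustive silylation followed by selective solvolysis of the labile silyl ester should leave the aryl silyl ether and the free acid; no stereocentre is involved and the E olefin is untouched.

Step 8
Reactants: 11 (6R,7S,10S)-6-hydroxyeudesm-4-en-3-one; 14 (E)-3-[4-(tert-butyldimethylsilyloxy)phenyl]prop-2-enoic acid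
Product: 16 (6R,7S,10S)-3-oxoeudesm-4-en-6-yl (E)-3-[4-(tert-butyldimethylsilyloxy)phenyl]prop-2-enoate, via mixed anhydride 15 (not isolated)
Conditions: 2,4,6-trichlorobenzoyl chloride, Et3N, THF, rt; then 11, DMAP, toluene, rt to 50 °C
Reagents that add atoms: none
Why: Yamaguchi esterification: the mixed trichlorobenzoic anhydride with DMAP should be a strong enough acyl donor for the axial, doubly flanked C6 hydroxyl, and acylation on oxygen retains the C6 configuration.

Step 9
Reactants: 16 (6R,7S,10S)-3-oxoeudesm-4-en-6-yl (E)-3-[4-(tert-butyldimethylsilyloxy)phenyl]prop-2-enoate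
Product: 17 (3S,6R,7S,10S)-3-hydroxyeudesm-4-en-6-yl (E)-3-[4-(tert-butyldimethylsilyloxy)phenyl]prop-2-enoate (3β-hydroxy)
Conditions: NaBH4, CeCl3·7H2O, MeOH/THF, −40 °C
Reagents that add atoms: none
Why: Luche reduction should be 1,2-selective for the enone carbonyl and spare the cinnamate, with axial hydride delivery from the α face of C3 (opposite the C14 methyl) giving the pseudo-equatorial 3β alcohol.

Step 10
Reactants: 17 (3S,6R,7S,10S)-3-hydroxyeudesm-4-en-6-yl (E)-3-[4-(tert-butyldimethylsilyloxy)phenyl]prop-2-enoate
Product: 21 (5R,6R,7S,10R)-eudesm-3-en-6-yl (E)-3-[4-(tert-butyldimethylsilyloxy)phenyl]prop-2-enoate, via hydrazone adduct 18 (not isolated), via sulfonyl hydrazine 19 (not isolated), via allylic diazene 20 (not isolated)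
Conditions: N-isopropylidene-N'-(2-nitrobenzenesulfonyl)hydrazine, PPh3, DEAD, THF, 0 °C to rt; then CF3CH2OH/H2O, rt
Reagents that add atoms: none
Why: Reductive 1,3-transposition of an allylic alcohol through a monoalkyl diazene: Mitsunobu displacement at C3 should occur with inversion from the open α face, hydrolysis and loss of sulfinic acid give the 3α-diazene, and its retro-ene loss of N2 transfers hydrogen suprafacially to the α face of C5, which sets the trans ring fusion (5R) and places the olefin at C3=C4.

Step 11
Reactants: 21 (5R,6R,7S,10R)-eudesm-3-en-6-yl (E)-3-[4-(tert-butyldimethylsilyloxy)phenyl]prop-2-enoate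
Product: 22 (5R,6R,7S,10R)-eudesm-3-en-6-yl (E)-3-(4-hydroxyphenyl)prop-2-enoate (target)
Conditions: TBAF, AcOH, THF, 0 °C
Reagents that add atoms: none
Why: Fluoride-mediated desilylation of the aryl silyl ether, buffered with acetic acid, should leave the ester, the olefins and all stereocentres untouched.

**Compound list**

1 | (+)-dihydrocarvone, (5R)-2-methyl-5-(prop-1-en-2-yl)cyclohexan-1-one, C2 epimer mixture | CC1CC[C@H](CC1=O)C(C)=C | starting material
2 | (5R)-2-methyl-5-(propan-2-yl)cyclohexan-1-one, C2 epimer mixture | CC1CC[C@H](CC1=O)C(C)C | intermediate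
3 | (R)-1-phenylethylamine | C[C@@H](N)c1ccccc1 | starting material
4 | (R)-N-[(5R)-2-methyl-5-(propan-2-yl)cyclohexylidene]-1-phenylethan-1-amine | CC1CC[C@H](CC1=N[C@H](C)c1ccccc1)C(C)C | intermediate
5 | ethyl vinyl ketone (pent-1-en-3-one) | CCC(=O)C=C | starting material
6 | (R)-N-[(2S,5R)-2-methyl-2-(3-oxopentyl)-5-(propan-2-yl)cyclohexylidene]-1-phenylethan-1-amine (not isolated) | CCC(=O)CC[C@]1(C)CC[C@@H](C(C)C)CC1=N[C@H](C)c1ccccc1 | intermediate
7 | (2S,5R)-2-methyl-2-(3-oxopentyl)-5-(propan-2-yl)cyclohexan-1-one | CCC(=O)CC[C@]1(C)CC[C@@H](C(C)C)CC1=O | intermediate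
8 | (7R,10S)-5-hydroxyeudesman-3-one, aldol ketol, C4 and C5 configuration not defined (not isolated) | CC1C(=O)CC[C@]2(C)CC[C@@H](C(C)C)CC12O | intermediate
9 | (7R,10S)-eudesm-4-en-3-one (7β-isopropyl, 10β-methyl) | CC1=C2C[C@H](C(C)C)CC[C@@]2(C)CCC1=O | intermediate
10 | (7S,10S)-eudesma-3,5-dien-3-yl acetate | CC1=C(OC(C)=O)CC[C@]2(C)CC[C@@H](C(C)C)C=C12 | intermediate
11 | (6R,7S,10S)-6-hydroxyeudesm-4-en-3-one (6β-hydroxy) | CC1=C2[C@H](O)[C@H](C(C)C)CC[C@@]2(C)CCC1=O | intermediate
12 | (E)-4-hydroxycinnamic acid | OC(=O)/C=C/c1ccc(O)cc1 | starting material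
13 | tert-butyldimethylsilyl (E)-3-[4-(tert-butyldimethylsilyloxy)phenyl]prop-2-enoate (not isolated) | CC(C)(C)[Si](C)(C)OC(=O)/C=C/c1ccc(O[Si](C)(C)C(C)(C)C)cc1 | intermediate
14 | (E)-3-[4-(tert-butyldimethylsilyloxy)phenyl]prop-2-enoic acid | OC(=O)/C=C/c1ccc(O[Si](C)(C)C(C)(C)C)cc1 | intermediate
15 | mixed anhydride of 14 with 2,4,6-trichlorobenzoic acid (not isolated) | O=C(/C=C/c1ccc(O[Si](C)(C)C(C)(C)C)cc1)OC(=O)c1c(Cl)cc(Cl)cc1Cl | intermediate
16 | (6R,7S,10S)-3-oxoeudesm-4-en-6-yl (E)-3-[4-(tert-butyldimethylsilyloxy)phenyl]prop-2-enoate | CC1=C2[C@H](OC(=O)/C=C/c3ccc(O[Si](C)(C)C(C)(C)C)cc3)[C@H](C(C)C)CC[C@@]2(C)CCC1=O | intermediate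
17 | (3S,6R,7S,10S)-3-hydroxyeudesm-4-en-6-yl (E)-3-[4-(tert-butyldimethylsilyloxy)phenyl]prop-2-enoate (3β-hydroxy) | CC1=C2[C@H](OC(=O)/C=C/c3ccc(O[Si](C)(C)C(C)(C)C)cc3)[C@H](C(C)C)CC[C@@]2(C)CC[C@@H]1O | intermediate
18 | 3α-[N-(2-nitrobenzenesulfonyl)-N'-isopropylidenehydrazinyl] derivative of the 6β-ester (not isolated) | CC1=C2[C@H](OC(=O)/C=C/c3ccc(O[Si](C)(C)C(C)(C)C)cc3)[C@H](C(C)C)CC[C@@]2(C)CC[C@H]1N(N=C(C)C)S(=O)(=O)c1ccccc1[N+](=O)[O-] | intermediate
19 | 3α-[N-(2-nitrobenzenesulfonyl)hydrazinyl] derivative of the 6β-ester (not isolated) | CC1=C2[C@H](OC(=O)/C=C/c3ccc(O[Si](C)(C)C(C)(C)C)cc3)[C@H](C(C)C)CC[C@@]2(C)CC[C@H]1N(N)S(=O)(=O)c1ccccc1[N+](=O)[O-] | intermediate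
20 | 3α-diazenyl derivative of the 6β-ester (not isolated) | CC1=C2[C@H](OC(=O)/C=C/c3ccc(O[Si](C)(C)C(C)(C)C)cc3)[C@H](C(C)C)CC[C@@]2(C)CC[C@H]1N=N | intermediate
21 | (5R,6R,7S,10R)-eudesm-3-en-6-yl (E)-3-[4-(tert-butyldimethylsilyloxy)phenyl]prop-2-enoate | CC1=CCC[C@]2(C)CC[C@@H](C(C)C)[C@@H](OC(=O)/C=C/c3ccc(O[Si](C)(C)C(C)(C)C)cc3)[C@@H]12 | intermediate
22 | (5R,6R,7S,10R)-eudesm-3-en-6-yl (E)-3-(4-hydroxyphenyl)prop-2-enoate | CC1=CCC[C@]2(C)CC[C@@H](C(C)C)[C@@H](OC(=O)/C=C/c3ccc(O)cc3)[C@@H]12 | target

**Step count and risks**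

Total steps: 11. Longest linear sequence: 10 steps (steps 1 to 6 and 8 to 11, from 1); step 7 is a one-step branch.

Steps most likely to fail:

Step 10. The Mitsunobu displacement at the hindered allylic C3 centre may be slow, so that ionization to an allyl cation and elimination to a diene compete with N-alkylation of the hydrazone. The fallback sets out from 17. Formylation with formic acetic anhydride and pyridine at 0 °C should give (3S,6R,7S,10S)-3-formyloxyeudesm-4-en-6-yl (E)-3-[4-(tert-butyldimethylsilyloxy)phenyl]prop-2-enoate F1. Hydrogenolysis of this allylic formate with Pd(OAc)2 and PBu3 in THF should follow: zerovalent palladium ionizes the unhindered C3 formate with inversion, the palladium formate loses CO2, and the hydride is delivered from the metal (α face) to the more substituted allyl terminus C5. This gives the trans-fused C3=C4 olefin and comes back to the route at 21.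

Step 6. Oxygen transfer to the dienyl acetate may lack site or facial selectivity (attack at C4 of the tetrasubstituted enol acetate, or from the α face of C6). The fallback sets out from 9. Allylic oxidation of the γ-methylene with Rh2(cap)4 (cap = caprolactamate) and tert-butyl hydroperoxide should give (7S,10S)-eudesm-4-ene-3,6-dione F2. Reduction with NaBH4 and CeCl3·7H2O in MeOH should deliver hydride to both carbonyls from the α face and give (3S,6R,7S,10S)-eudesm-4-ene-3,6-diol F3 (3β,6β). MnO2 in CH2Cl2 should then reoxidize only the unhindered C3 allylic alcohol, and the sequence comes back to the route at 11.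

Step 8. Acyl transfer to the axial, doubly flanked C6 hydroxyl may be slow, which leaves time for base-induced isomerization of the γ-hydroxy enone. The fallback sets out from 11. DCC-mediated esterification with diethylphosphonoacetic acid, which reacts through its ketene and is a slim acyl donor, should give (6R,7S,10S)-3-oxoeudesm-4-en-6-yl 2-(diethoxyphosphoryl)acetate F4. Horner–Wadsworth–Emmons olefination with commercial 4-(tert-butyldimethylsilyloxy)benzaldehyde (LiCl, DBU, MeCN) should then build the E-cinnamate on the ester and come back to the route at 16.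

Further compounds
F1 | step 10 | (3S,6R,7S,10S)-3-formyloxyeudesm-4-en-6-yl (E)-3-[4-(tert-butyldimethylsilyloxy)phenyl]prop-2-enoate | CC1=C2[C@H](OC(=O)/C=C/c3ccc(O[Si](C)(C)C(C)(C)C)cc3)[C@H](C(C)C)CC[C@@]2(C)CC[C@@H]1OC=O
F2 | step 6 | (7S,10S)-eudesm-4-ene-3,6-dione | CC1=C2C(=O)[C@H](C(C)C)CC[C@@]2(C)CCC1=O
F3 | step 6 | (3S,6R,7S,10S)-eudesm-4-ene-3,6-diol | CC1=C2[C@H](O)[C@H](C(C)C)CC[C@@]2(C)CC[C@@H]1O
F4 | step 8 | (6R,7S,10S)-3-oxoeudesm-4-en-6-yl 2-(diethoxyphosphoryl)acetate | CC1=C2[C@H](OC(=O)CP(=O)(OCC)OCC)[C@H](C(C)C)CC[C@@]2(C)CCC1=O
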